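**Plan**

- Retrosynthesis: after removal of four benzyl and two silyl groups, the pyranone ring is cut at C4–C4a (Friedel–Crafts acylation) and at O1–C2 (Mitsunobu etherification). This leaves a pentasubstituted phenol and a chiral β-hydroxy ester.
- The benzene A ring of that phenol is cut at C8–C8a, C6–C7 and C4a–C8a into a 3-siloxycyclobutenone and a siloxyalkyne. The cyclobutenone is itself the siloxyalkyne plus ketene.
- Feature used: the A ring (C4a, C5–C8, C8a) is a hexasubstituted phloroglucinol with the same 2,3-dihydroxybenzyl group on C6 and C8 and three differently used oxygens (O1, 5-OH, 7-OH). One siloxyalkyne therefore supplies both the C5–C6 and the C7–C8 pair, and ketene supplies C4a–C8a.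
- Forward order: benzyl-protected aryl side chain, siloxyalkyne, cyclobutenone, A ring by benzannulation, aryl ether, pyranone ring by acylation, deprotection.
- Stereochemistry: the only stereocentre, C2 (S), comes from ethyl (R)-3-hydroxy-3-phenylpropanoate by inversion in the Mitsunobu step and is not part of any later bond change.

Key step: step 7

Remarks on the chemistry: the given stereodescriptor corresponds to the (2S)-flavanone, and the route is planned for it. Ketene is taken as a gas from a laboratory ketene generator (acetone pyrolysis); its generation is not counted as a step. Ethynylmagnesium bromide is the commercial THF solution.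

**Route**

Step 1
Reactants: 1 2,3-dihydroxybenzaldehyde
Product: 2 2,3-bis(benzyloxy)benzaldehyde
Conditions: BnBr (2.4 equiv), K2CO3, DMF, 60 °C
Reagents that add atoms: benzyl bromide, BrCc1ccccc1
Why: Williamson etherification of both catechol hydroxyls with benzyl bromide under carbonate base is routine and leaves the aldehyde untouched.

Step 2
Reactants: 2 2,3-bis(benzyloxy)benzaldehyde
Product: 3 [2,3-bis(benzyloxy)phenyl]methanol
Conditions: NaBH4, MeOH/THF, 0 °C
Reagents that add atoms: none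
Why: Borohydride reduction of an aryl aldehyde to the benzylic alcohol is chemoselective in the presence of aryl benzyl ethers.

Step 3
Reactants: 3 [2,3-bis(benzyloxy)phenyl]methanol
Product: 4 1,2-bis(benzyloxy)-3-(bromomethyl)benzene
Conditions: PBr3 (0.4 equiv), Et2O, 0 °C
Reagents that add atoms: phosphorus tribromide, BrP(Br)Br
Why: Bromination of an electron-rich benzylic alcohol with PBr3 proceeds by SN2 displacement of the phosphite ester at 0 °C and does not touch the aryl benzyl ethers.

Step 4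
Reactants: 4 1,2-bis(benzyloxy)-3-(bromomethyl)benzene; 5 ethynylmagnesium bromide
Product: 6 1,2-bis(benzyloxy)-3-(prop-2-yn-1-yl)benzene
Conditions: HC≡CMgBr (0.5 M in THF, 2 equiv), CuBr·SMe2 (10 mol %), THF, rt → 45 °C
Reagents that add atoms: none
Why: Copper-catalysed cross-coupling of a benzylic bromide with ethynylmagnesium bromide is a standard entry to 3-arylprop-1-ynes, and excess Grignard reagent with moderate temperature limits double alkylation and isomerisation to the allene.

Step 5
Reactants: 6 1,2-bis(benzyloxy)-3-(prop-2-yn-1-yl)benzene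
Product: 9 3-[2,3-bis(benzyloxy)phenyl]prop-1-yn-1-yl triisopropylsilyl ether, via lithium acetylide 7 (not isolated), via lithium ynolate 8 (not isolated)
Conditions: n-BuLi (1.05 equiv), THF, −78 °C; LiOOt-Bu (from t-BuOOH/LiHMDS), −78 → 0 °C; TIPSOTf, −78 → 0 °C
Reagents that add atoms: tert-butyl hydroperoxide, CC(C)(C)OO; triisopropylsilyl trifluoromethanesulfonate, CC(C)[Si](OS(=O)(=O)C(F)(F)F)(C(C)C)C(C)C
Why: Kinetic deprotonation of the terminal alkyne, oxygen transfer from lithium tert-butyl peroxide to the acetylide (Julia oxidation) and O-silylation of the resulting ynolate with the bulky silyl triflate is the established route from terminal alkynes to triisopropylsiloxyalkynes.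

Step 6
Reactants: 9 3-[2,3-bis(benzyloxy)phenyl]prop-1-yn-1-yl triisopropylsilyl ether; 10 ketene
Product: 11 2-[2,3-bis(benzyloxy)benzyl]-3-[(triisopropylsilyl)oxy]cyclobut-2-en-1-one
Conditions: ketene (gas, excess), CH2Cl2, 0 °C
Reagents that add atoms: none
Why: Thermal [2+2] cycloaddition of ketene with an electron-rich siloxyalkyne gives 3-siloxycyclobutenones, the nucleophilic benzyl-bearing alkyne carbon bonding to the ketene carbonyl carbon so that the benzyl group sits at C2 next to the carbonyl.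

Step 7
Reactants: 11 2-[2,3-bis(benzyloxy)benzyl]-3-[(triisopropylsilyl)oxy]cyclobut-2-en-1-one; 9 3-[2,3-bis(benzyloxy)phenyl]prop-1-yn-1-yl triisopropylsilyl ether
Product: 16 2,4-bis[2,3-bis(benzyloxy)benzyl]-3,5-bis[(triisopropylsilyl)oxy]phenol, via vinylketene 12 (not isolated), via vinylcyclobutenone 13 (not isolated), via dienylketene 14 (not isolated), via cyclohexadienone 15 (not isolated)
Conditions: 9 (1.5 equiv), toluene (degassed), 80 → 110 °C, sealed tube
Reagents that add atoms: none
Why: On heating, 11 undergoes 4π-electrocyclic ring opening to vinylketene 12, whose ketene C=C adds [2+2] to siloxyalkyne 9 to give vinylcyclobutenone 13; a second 4π opening gives dienylketene 14, which closes to cyclohexadienone 15 and tautomerises to phenol 16. The closest known reaction type is the Danheiser benzannulation of cyclobutenones with triisopropylsiloxyalkynes, here with a 3-siloxycyclobutenone as the vinylketene source. The one ring that is closed, the benzenoid A ring, forms by 6π electrocyclisation of 14 (C4a–C8a bond) after the C8–C8a and C6–C7 bonds have been made in the ketene–alkyne cycloaddition. No stereocentre is created, because the quaternary carbon of 13 is lost again on ring opening and 16 is achiral. The step needs regioselectivity in the [2+2] event, which the polarisation of the partners secures: the benzyl-bearing β-carbon of 9 is the nucleophilic terminus and bonds to the electrophilic ketene carbonyl carbon, so each benzyl group ends between two oxygens and the CH carbon lies next to the free hydroxyl. An excess of the electron-rich alkyne should make the cross-cycloaddition faster than dimerisation of 12 or its capture by the product phenol.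

Step 8
Reactants: 16 2,4-bis[2,3-bis(benzyloxy)benzyl]-3,5-bis[(triisopropylsilyl)oxy]phenol; 17 ethyl (R)-3-hydroxy-3-phenylpropanoate
Product: 19 ethyl (3S)-3-{2,4-bis[2,3-bis(benzyloxy)benzyl]-3,5-bis[(triisopropylsilyl)oxy]phenoxy}-3-phenylpropanoate, via alkoxyphosphonium ion 18 (not isolated)
Conditions: PPh3, DIAD (slow addition), toluene, 0 °C → rt
Reagents that add atoms: none
Why: Mitsunobu etherification of a phenol with a secondary benzylic alcohol proceeds by SN2 displacement of the alkoxyphosphonium ion, so the (R)-carbinol of 17 is inverted and the new C–O stereocentre (the future C2) is set as S, while low temperature and a non-polar solvent are chosen to hold back dehydration to the cinnamate.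

Step 9
Reactants: 19 ethyl (3S)-3-{2,4-bis[2,3-bis(benzyloxy)benzyl]-3,5-bis[(triisopropylsilyl)oxy]phenoxy}-3-phenylpropanoate
Product: 20 (3S)-3-{2,4-bis[2,3-bis(benzyloxy)benzyl]-3,5-bis[(triisopropylsilyl)oxy]phenoxy}-3-phenylpropanoic acid
Conditions: LiOH·H2O, THF/H2O (3:1), 0 °C → rt; then 1 M HCl to pH 3
Reagents that add atoms: lithium hydroxide, [Li+].[OH-]
Why: Saponification of the unhindered ethyl ester at or below room temperature should be faster than β-elimination of the aryloxide or attack on the doubly ortho-substituted aryl silyl ethers, and the stereocentre is not involved.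

Step 10
Reactants: 20 (3S)-3-{2,4-bis[2,3-bis(benzyloxy)benzyl]-3,5-bis[(triisopropylsilyl)oxy]phenoxy}-3-phenylpropanoic acid
Product: 22 (2S)-6,8-bis[2,3-bis(benzyloxy)benzyl]-2-phenyl-5,7-bis[(triisopropylsilyl)oxy]-2,3-dihydro-4H-chromen-4-one, via mixed anhydride 21 (not isolated)
Conditions: TFAA (2 equiv), CH2Cl2, 0 °C
Reagents that add atoms: none
Why: Intramolecular Friedel–Crafts acylation through the mixed trifluoroacetic anhydride closes the pyranone ring at the only unsubstituted A-ring carbon, which is activated by one ortho ether oxygen and by one ortho and one para silyloxy group, and the stereocentre is not part of the reacting bonds.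

Step 11
Reactants: 22 (2S)-6,8-bis[2,3-bis(benzyloxy)benzyl]-2-phenyl-5,7-bis[(triisopropylsilyl)oxy]-2,3-dihydro-4H-chromen-4-one
Product: 23 (2S)-6,8-bis[2,3-bis(benzyloxy)benzyl]-5,7-dihydroxy-2-phenyl-2,3-dihydro-4H-chromen-4-one
Conditions: TBAF/AcOH (1:1), THF, 0 °C
Reagents that add atoms: none
Why: Fluoride cleaves the aryl silyl ethers by Si–O to Si–F exchange, and buffering with acetic acid keeps the medium non-basic so that the flavanone does not open to the chalcone and lose its configuration.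

Step 12
Reactants: 23 (2S)-6,8-bis[2,3-bis(benzyloxy)benzyl]-5,7-dihydroxy-2-phenyl-2,3-dihydro-4H-chromen-4-one
Product: 24 (2S)-6,8-bis(2,3-dihydroxybenzyl)-5,7-dihydroxy-2-phenyl-2,3-dihydro-4H-chromen-4-one
Conditions: H2 (1 atm), 10% Pd/C, EtOAc/MeOH, rt
Reagents that add atoms: none
Why: Hydrogenolysis of aryl benzyl ethers over palladium on carbon at ambient pressure is faster than cleavage of the cyclic benzylic C2–O bond or reduction of the aryl ketone, as is usual for benzyl-protected flavanones, and releases the four catechol hydroxyls.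

**Compound list**

1 | 2,3-dihydroxybenzaldehyde | O=Cc1cccc(O)c1O | starting material
2 | 2,3-bis(benzyloxy)benzaldehyde | O=Cc1cccc(OCc2ccccc2)c1OCc1ccccc1 | intermediate
3 | [2,3-bis(benzyloxy)phenyl]methanol | OCc1cccc(OCc2ccccc2)c1OCc1ccccc1 | intermediate
4 | 1,2-bis(benzyloxy)-3-(bromomethyl)benzene | BrCc1cccc(OCc2ccccc2)c1OCc1ccccc1 | intermediate
5 | ethynylmagnesium bromide | C#C[Mg]Br | starting material
6 | 1,2-bis(benzyloxy)-3-(prop-2-yn-1-yl)benzene | C#CCc1cccc(OCc2ccccc2)c1OCc1ccccc1 | intermediate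
7 | lithium 3-[2,3-bis(benzyloxy)phenyl]prop-1-yn-1-ide (lithium acetylide) | [Li]C#CCc1cccc(OCc2ccccc2)c1OCc1ccccc1 | intermediate
8 | lithium 3-[2,3-bis(benzyloxy)phenyl]prop-1-yn-1-olate (lithium ynolate) | [Li]OC#CCc1cccc(OCc2ccccc2)c1OCc1ccccc1 | intermediate
9 | 3-[2,3-bis(benzyloxy)phenyl]prop-1-yn-1-yl triisopropylsilyl ether | CC(C)[Si](OC#CCc1cccc(OCc2ccccc2)c1OCc1ccccc1)(C(C)C)C(C)C | intermediate
10 | ketene | C=C=O | starting material
11 | 2-[2,3-bis(benzyloxy)benzyl]-3-[(triisopropylsilyl)oxy]cyclobut-2-en-1-one | O=C1CC(O[Si](C(C)C)(C(C)C)C(C)C)=C1Cc1cccc(OCc2ccccc2)c1OCc1ccccc1 | intermediate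
12 | 2-[2,3-bis(benzyloxy)benzyl]-3-[(triisopropylsilyl)oxy]buta-1,3-dien-1-one (vinylketene) | O=C=C(Cc1cccc(OCc2ccccc2)c1OCc1ccccc1)C(=C)O[Si](C(C)C)(C(C)C)C(C)C | intermediate
13 | 2,4-bis[2,3-bis(benzyloxy)benzyl]-3-[(triisopropylsilyl)oxy]-4-{1-[(triisopropylsilyl)oxy]ethenyl}cyclobut-2-en-1-one (racemic vinylcyclobutenone) | O=C1C(Cc2cccc(OCc3ccccc3)c2OCc2ccccc2)=C(O[Si](C(C)C)(C(C)C)C(C)C)C1(Cc1cccc(OCc2ccccc2)c1OCc1ccccc1)C(=C)O[Si](C(C)C)(C(C)C)C(C)C | intermediate
14 | (3E)-2,4-bis[2,3-bis(benzyloxy)benzyl]-3,5-bis[(triisopropylsilyl)oxy]hexa-1,3,5-trien-1-one (dienylketene, ketene and vinyl groups cis) | O=C=C(Cc1cccc(OCc2ccccc2)c1OCc1ccccc1)/C(O[Si](C(C)C)(C(C)C)C(C)C)=C(/Cc1cccc(OCc2ccccc2)c1OCc1ccccc1)C(=C)O[Si](C(C)C)(C(C)C)C(C)C | intermediate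
15 | 2,4-bis[2,3-bis(benzyloxy)benzyl]-3,5-bis[(triisopropylsilyl)oxy]cyclohexa-2,4-dien-1-one | O=C1CC(O[Si](C(C)C)(C(C)C)C(C)C)=C(Cc2cccc(OCc3ccccc3)c2OCc2ccccc2)C(O[Si](C(C)C)(C(C)C)C(C)C)=C1Cc1cccc(OCc2ccccc2)c1OCc1ccccc1 | intermediate
16 | 2,4-bis[2,3-bis(benzyloxy)benzyl]-3,5-bis[(triisopropylsilyl)oxy]phenol | Oc1cc(O[Si](C(C)C)(C(C)C)C(C)C)c(Cc2cccc(OCc3ccccc3)c2OCc2ccccc2)c(O[Si](C(C)C)(C(C)C)C(C)C)c1Cc1cccc(OCc2ccccc2)c1OCc1ccccc1 | intermediate
17 | ethyl (R)-3-hydroxy-3-phenylpropanoate | CCOC(=O)C[C@@H](O)c1ccccc1 | starting material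
18 | {[(1R)-3-ethoxy-3-oxo-1-phenylpropyl]oxy}triphenylphosphonium (alkoxyphosphonium ion) | CCOC(=O)C[C@@H](O[P+](c1ccccc1)(c1ccccc1)c1ccccc1)c1ccccc1 | intermediate
19 | ethyl (3S)-3-{2,4-bis[2,3-bis(benzyloxy)benzyl]-3,5-bis[(triisopropylsilyl)oxy]phenoxy}-3-phenylpropanoate | CCOC(=O)C[C@H](Oc1cc(O[Si](C(C)C)(C(C)C)C(C)C)c(Cc2cccc(OCc3ccccc3)c2OCc2ccccc2)c(O[Si](C(C)C)(C(C)C)C(C)C)c1Cc1cccc(OCc2ccccc2)c1OCc1ccccc1)c1ccccc1 | intermediate
20 | (3S)-3-{2,4-bis[2,3-bis(benzyloxy)benzyl]-3,5-bis[(triisopropylsilyl)oxy]phenoxy}-3-phenylpropanoic acid | O=C(O)C[C@H](Oc1cc(O[Si](C(C)C)(C(C)C)C(C)C)c(Cc2cccc(OCc3ccccc3)c2OCc2ccccc2)c(O[Si](C(C)C)(C(C)C)C(C)C)c1Cc1cccc(OCc2ccccc2)c1OCc1ccccc1)c1ccccc1 | intermediate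
21 | (3S)-3-{2,4-bis[2,3-bis(benzyloxy)benzyl]-3,5-bis[(triisopropylsilyl)oxy]phenoxy}-3-phenylpropanoic trifluoroacetic anhydride (mixed anhydride) | O=C(C[C@H](Oc1cc(O[Si](C(C)C)(C(C)C)C(C)C)c(Cc2cccc(OCc3ccccc3)c2OCc2ccccc2)c(O[Si](C(C)C)(C(C)C)C(C)C)c1Cc1cccc(OCc2ccccc2)c1OCc1ccccc1)c1ccccc1)OC(=O)C(F)(F)F | intermediate
22 | (2S)-6,8-bis[2,3-bis(benzyloxy)benzyl]-2-phenyl-5,7-bis[(triisopropylsilyl)oxy]-2,3-dihydro-4H-chromen-4-one | O=C1C[C@@H](c2ccccc2)Oc2c(Cc3cccc(OCc4ccccc4)c3OCc3ccccc3)c(O[Si](C(C)C)(C(C)C)C(C)C)c(Cc3cccc(OCc4ccccc4)c3OCc3ccccc3)c(O[Si](C(C)C)(C(C)C)C(C)C)c21 | intermediate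
23 | (2S)-6,8-bis[2,3-bis(benzyloxy)benzyl]-5,7-dihydroxy-2-phenyl-2,3-dihydro-4H-chromen-4-one | O=C1C[C@@H](c2ccccc2)Oc2c(Cc3cccc(OCc4ccccc4)c3OCc3ccccc3)c(O)c(Cc3cccc(OCc4ccccc4)c3OCc3ccccc3)c(O)c21 | intermediate
24 | (2S)-6,8-bis(2,3-dihydroxybenzyl)-5,7-dihydroxy-2-phenyl-2,3-dihydro-4H-chromen-4-one (CNP0059702.1) | O=C1C[C@@H](c2ccccc2)Oc2c(Cc3cccc(O)c3O)c(O)c(Cc3cccc(O)c3O)c(O)c21 | target

**Step count and risks**

Total step count: 12. Longest linear sequence: 12 steps (1 → 24); siloxyalkyne 9 is used twice, in steps 6 and 7, so there is no shorter convergent branch.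

Steps most likely to fail:

1. Step 7. The vinylketene may be lost to dimerisation, to desilylation of the sensitive siloxycyclobutenone before it opens, or to capture by the product phenol, so that the cross-benzannulation does not run cleanly. The fallback gives up the de novo ring construction and uses electrophilic substitution on a preformed flavanone. It sets out from alcohol 3, which is heated (2.5 equiv) with commercial (2S)-5,7-dihydroxy-2-phenyl-2,3-dihydro-4H-chromen-4-one (pinocembrin) F1 and ZnCl2 in dioxane at 80 °C. Double Friedel–Crafts benzylation at the only two free A-ring carbons, C6 and C8, should give 23, where the route is rejoined for step 12.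

2. Step 8. The activated β-hydroxy ester may dehydrate to ethyl cinnamate through its alkoxyphosphonium ion, and substitution with ion-pair character at the benzylic carbon may erode the configuration. The fallback removes the acidifying ester from the coupling partner. It sets out from phenol 16, which is coupled (PPh3, DIAD, toluene, 0 °C) with commercial (R)-1-phenylbut-3-en-1-ol F2 to give, with inversion, 1-{[(1S)-1-phenylbut-3-en-1-yl]oxy}-2,4-bis[2,3-bis(benzyloxy)benzyl]-3,5-bis[(triisopropylsilyl)oxy]benzene F3. Lemieux–Johnson cleavage of the terminal alkene (OsO4 cat., NaIO4, 2,6-lutidine, dioxane/H2O) should give (3S)-3-{2,4-bis[2,3-bis(benzyloxy)benzyl]-3,5-bis[(triisopropylsilyl)oxy]phenoxy}-3-phenylpropanal F4. Pinnick oxidation (NaClO2, NaH2PO4, 2-methylbut-2-ene, t-BuOH/H2O) then leads to acid 20, where the route is rejoined for step 10.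

3. Step 5. Base-induced propargyl-to-allenyl isomerisation at the doubly activated benzylic methylene, or incomplete oxygen transfer to the acetylide, may spoil the siloxyalkyne. The fallback reaches the same ynolate from an ester by the Kowalski rearrangement. It sets out from bromide 4, which is ethoxycarbonylated (CO 1 atm, EtOH, PdCl2(PPh3)2 cat., K2CO3, THF, 50 °C) to ethyl [2,3-bis(benzyloxy)phenyl]acetate F5. Addition of LiCHBr2 (CH2Br2, LiTMP, THF, −78 °C) and collapse of the adduct under LiHMDS should give 1,1-dibromo-3-[2,3-bis(benzyloxy)phenyl]propan-2-one F6 as its enolate. n-BuLi (−78 °C → rt) then effects bromine–lithium exchange and rearrangement to lithium ynolate 8, which is silylated with TIPSOTf as in step 5, so the route is rejoined at 8 and 9.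

Further compounds
F1 | step 7 | (2S)-5,7-dihydroxy-2-phenyl-2,3-dihydro-4H-chromen-4-one (pinocembrin) | O=C1C[C@@H](c2ccccc2)Oc2cc(O)cc(O)c21
F2 | step 8 | (R)-1-phenylbut-3-en-1-ol | C=CC[C@@H](O)c1ccccc1
F3 | step 8 | 1-{[(1S)-1-phenylbut-3-en-1-yl]oxy}-2,4-bis[2,3-bis(benzyloxy)benzyl]-3,5-bis[(triisopropylsilyl)oxy]benzene | C=CC[C@H](Oc1cc(O[Si](C(C)C)(C(C)C)C(C)C)c(Cc2cccc(OCc3ccccc3)c2OCc2ccccc2)c(O[Si](C(C)C)(C(C)C)C(C)C)c1Cc1cccc(OCc2ccccc2)c1OCc1ccccc1)c1ccccc1
F4 | step 8 | (3S)-3-{2,4-bis[2,3-bis(benzyloxy)benzyl]-3,5-bis[(triisopropylsilyl)oxy]phenoxy}-3-phenylpropanal | O=CC[C@H](Oc1cc(O[Si](C(C)C)(C(C)C)C(C)C)c(Cc2cccc(OCc3ccccc3)c2OCc2ccccc2)c(O[Si](C(C)C)(C(C)C)C(C)C)c1Cc1cccc(OCc2ccccc2)c1OCc1ccccc1)c1ccccc1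
F5 | step 5 | ethyl [2,3-bis(benzyloxy)phenyl]acetate | CCOC(=O)Cc1cccc(OCc2ccccc2)c1OCc1ccccc1
F6 | step 5 | 1,1-dibromo-3-[2,3-bis(benzyloxy)phenyl]propan-2-one | O=C(Cc1cccc(OCc2ccccc2)c1OCc1ccccc1)C(Br)Br
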